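Readings and results come from a simulation from invented constants; scatter was added.

The target in these readings is a sum of free target and its crystals, and the question concerns the free part.

| flask | substrate | remark | time |
|---|---|---|---|
| north-west | 0.37 M | run made earlier |  |
| south-west | 1.8 M | run made earlier |  |
| grey | 0.30 M |  | 40 min |
| ochre | 0.40 M |  | 40 min |
| green | 0.60 M |  | 40 min |
| red | 1.0 M |  | 40 min |
| teal | 1.5 M |  | 40 min |

| run | time / min | target / % | substrate / % |
|---|---|---|---|
| north-west | 2.50 | 15 | 9 |
| north-west | 8.00 | 27 | 9 |
| north-west | 12.0 | 35 | 10 |
| north-west | 20.0 | 46 | 9 |
| north-west | 30.0 | 54 | 6 |
| south-west | 6.00 | 29 | 9 |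
| south-west | 12.0 | 36 | 7 |
| south-west | 15.0 | 45 | 8 |
| south-west | 25.0 | 62 | 4 |
| south-west | 30.0 | 62 | 6 |

(readings scatter by 2 percentage points)

- what is said of target includes crystals
- crystals is a solid; its amount is given per volume of the solution
- steps that have been proposed: substrate <-> target; substrate <-> isomer of the product; crystals <-> target
- the concentration of target that is asked is that of its free form alone
- "hardly changes" means that all values lie within two and a half points (for a concentration: within two and a half percent of the largest)

- [target] (only what is free in solution) at the end for grey, ochre, green, red, teal, in this order
- the shape of the row from first to last (falls, then rises / falls all the way / rises, then falls / rises all the way / hardly changes)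

*What do you follow at the bench?* The pool: whatever is not yet target, so substrate plus isomer of the product. In the north-west run at 8.00 min, substrate reads 9 % and the isomer, by difference, 64.0 %. The isomer is the resting state.

*Why did the south-west run get further?* At 30.0 min it read 62 % target, more than the 54 % of the north-west run. Suppose crystals stand in both runs. Free target then stays near saturation, and its return to the pool is a constant trickle. The pool concentration falls at a rate proportional to its distance above a fixed level, which integrates simply: share of pool left = level/charge + (1 − level/charge)·exp(−kt).

*And the constants?* Two runs give two equations. Their difference gives 0.0373 M, which is the level times the share already drained. That leaves a decay factor of 0.359, so k is 0.0341 min⁻¹. The level comes out at 0.0582 M: this is the floor, the pool concentration in balance with a saturated solution.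

*How firm is that?* Not very. It rests on a difference of 8 percentage points between two readings, each with a scatter of 2 points.

*Does the floor give free target?* No: the readings give free target and crystals as one sum. With crystals standing, my own reckoning expects a nearly level row, at a height left open.

The forecast differs: 0.175 M, 0.232 M, 0.3 M, 0.3 M, 0.3 M, shape rises all the way, with a cap it calls “which is poorly determined”.

The flask gives 0.0203 M, 0.0204 M, 0.0206 M, 0.0211 M, 0.0217 M, and the shape is rises all the way. In grey at 40.0 min, crystals make up 52.1 % of the charge, within a target of 58.9 %.

    substrate ⇌ target (K = 2.40, k = 0.00430 s⁻¹)
    substrate ⇌ isomer of the product (K = 6.50, k = 0.0230 s⁻¹)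
    crystals ⇌ target, rate k3*(cs3 - [target]) while solid is left; crystals form when [target] > cs3 (solubility = 20.0 mM, k = 0.110 s⁻¹)

With the floor and k, the pool in grey at 40 min reckons to 40.0 %, and the flask holds 41.1 %. For teal, the floor comes to 3.88 % of the charge, and at 400 min teal's pool stands at 4.17 %.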